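The seven-membered lactone (ring-fusion carbon C6–O7–C8(=O)–C9H2–C10H(OH)–C11H2–ring-fusion carbon C12) is, without O7, a 3-hydroxycyclohexanone: C9–C10 is an aldol bond and C6–C12 a Michael bond. Both are made at once by an amine-catalysed domino Michael/aldol reaction of methyl acetoacetate with a silylated enynal, neither of which resembles the target. The catalyst sets C12, and equilibration relays C6 and C10. Baeyer–Villiger insertion of O7, Sonogashira union with a δ-lactone-derived (Z)-iodoalkene and ring-closing metathesis of the trisubstituted C4=C5 alkene complete the ten-membered ring.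

Key step: step 2

Remark: atom numbers are C1 (CH–O bearing Et), C2, C3, C4(Me)=C5, C6, O7, C8(=O), C9, C10(OH), C11, C12, C13=C14, C15(Me)=C16, C17, C18(=O)–O–C1; the sense of induction of the (S)-configured amine catalyst is assumed from the usual face-shielding model.

Step 1
Reactants: 1 3-(trimethylsilyl)prop-2-ynal; 2 (triphenylphosphoranylidene)acetaldehyde
Product: 3 (E)-5-(trimethylsilyl)pent-2-en-4-ynal
Conditions: CH2Cl2, rt (1 in slight excess)
Reagents that add atoms: none
Why: Wittig olefination with the stabilised formyl ylide should be E-selective and stop after one homologation because ynal 1 is more electrophilic than enal 3.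

Step 2
Reactants: 3 (E)-5-(trimethylsilyl)pent-2-en-4-ynal; 4 methyl acetoacetate
Product: 6 methyl (1S,4S,6R)-4-hydroxy-2-oxo-6-[(trimethylsilyl)ethynyl]cyclohexane-1-carboxylate, via Michael adduct 5 (not isolated)
Conditions: (S)-2-{bis[3,5-bis(trifluoromethyl)phenyl](trimethylsilyloxy)methyl}pyrrolidine (10 mol%), PhCO2H (10 mol%), toluene, 0 °C → rt; then Et3N (cat.), rt
Reagents that add atoms: none
Why: The amine condenses with enal 3 to an E-iminium ion, one face of which is shielded by the diaryl(silyloxy)methyl group, so the enol of 4 adds to C12 from the open face (organocatalytic Michael addition, forming C6–C12) and hydrolysis releases keto aldehyde 5. The methyl ketone of 5 then closes onto the aldehyde in a 6-(enolexo)-exo-trig aldol reaction that forms C9–C10; the closest known reaction type is the amine-catalysed domino Michael/aldol reaction of β-keto esters with enals to 3-hydroxycyclohexanones. C12 is set by the catalyst, C6 by epimerisation of the β-keto ester (ester trans to the alkynyl group), and C10 by the reversible aldol step, which should settle on the all-equatorial isomer with OH cis to the alkynyl group. The step needs 1,4- rather than 1,6-addition to the enynal, which the larger LUMO coefficient at C12 and the silyl cap on the alkyne terminus should secure, and it needs the aldol to stop before dehydration, which the absence of strong acid and heat should secure.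

Step 3
Reactants: 6 hydroxy keto ester
Product: 7 methyl (1S,4S,6R)-4-[(tert-butyldimethylsilyl)oxy]-2-oxo-6-[(trimethylsilyl)ethynyl]cyclohexane-1-carboxylate
Conditions: TBSCl, imidazole, DMF, 0 °C → rt
Reagents that add atoms: tert-butyldimethylsilyl chloride, CC(C)(C)[Si](C)(C)Cl
Why: Silyl ether formation at the only free hydroxyl; TBSCl/imidazole should not silylate the β-keto ester.

Step 4
Reactants: 7 silyl ether
Product: 8 2-(hydroxymethyl)-5-[(tert-butyldimethylsilyl)oxy]-3-[(trimethylsilyl)ethynyl]cyclohexan-1-ol (C8 epimers; C6, C10, C12 as in 7)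
Conditions: LiBH4, THF/MeOH, 0 °C → rt
Reagents that add atoms: none
Why: Hydride reduction of the ketone and then, chelation-assisted, of the ester gives the 1,3-diol; C6 keeps the trans arrangement to C12 reached by equilibration, and the new C8 carbinol is erased in step 8.

Step 5
Reactants: 8 diol
Product: 9 3-ethynyl-2-(hydroxymethyl)-5-[(tert-butyldimethylsilyl)oxy]cyclohexan-1-ol (C8 epimers)
Conditions: K2CO3 (cat.), MeOH, rt
Reagents that add atoms: none
Why: Methoxide-mediated protodesilylation of the alkynylsilane; the TBS ether is stable to these conditions.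

Step 6
Reactants: 9 alkynyl diol
Product: 10 6-ethynyl-2-hydroxy-4-[(tert-butyldimethylsilyl)oxy]cyclohexane-1-carbaldehyde (C8 epimers)
Conditions: TEMPO (cat.), PhI(OAc)2, CH2Cl2, rt
Reagents that add atoms: none
Why: Oxoammonium (TEMPO) oxidation is selective for the primary over the secondary alcohol.

Step 7
Reactants: 10 hydroxy aldehyde
Product: 11 2-ethenyl-3-ethynyl-5-[(tert-butyldimethylsilyl)oxy]cyclohexan-1-ol (C8 epimers)
Conditions: Ph3PCH3Br, KOtBu (excess), THF, 0 °C
Reagents that add atoms: methylenetriphenylphosphorane (from Ph3PCH3Br and KOtBu), C=P(c1ccccc1)(c1ccccc1)c1ccccc1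
Why: Wittig methylenation of the aldehyde; excess ylide compensates for the free OH and the alkyne C–H.

Step 8
Reactants: 11 vinyl alcohol
Product: 12 (2S,3R,5S)-5-[(tert-butyldimethylsilyl)oxy]-2-ethenyl-3-ethynylcyclohexan-1-one
Conditions: Dess–Martin periodinane, CH2Cl2, 0 °C
Reagents that add atoms: none
Why: Dess–Martin oxidation under near-neutral conditions should return the C8 ketone without moving the β,γ-alkene into conjugation.

Step 9
Reactants: 12 ketone
Product: 13 (4S,6S,7S)-4-[(tert-butyldimethylsilyl)oxy]-7-ethenyl-6-ethynyloxepan-2-one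
Conditions: mCPBA, CH2Cl2, 0 °C → rt
Reagents that add atoms: meta-chloroperoxybenzoic acid, OOC(=O)c1cccc(Cl)c1
Why: Baeyer–Villiger oxidation: the secondary allylic carbon C6 migrates in preference to primary C9 and with retention, so O7 is inserted between C6 and C8; the terminal alkene and alkyne should be epoxidised more slowly.

Step 10
Reactants: 14 (S)-2-ethyloxirane
Product: 15 (S)-hex-5-en-3-ol
Conditions: vinylmagnesium bromide, CuI (cat.), THF, −30 °C
Reagents that add atoms: vinylmagnesium bromide, C=C[Mg]Br
Why: Copper-catalysed Grignard opening of the epoxide at its unsubstituted carbon leaves the bought stereocentre (C1) untouched.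

Step 11
Reactants: 15 (S)-hex-5-en-3-ol
Product: 16 (S)-hex-5-en-3-yl acrylate
Conditions: acryloyl chloride, Et3N, DMAP (cat.), CH2Cl2, 0 °C
Reagents that add atoms: acryloyl chloride, C=CC(=O)Cl
Why: Acylation of the secondary alcohol.

Step 12
Reactants: 16 acrylate
Product: 17 (S)-6-ethyl-5,6-dihydro-2H-pyran-2-one
Conditions: Grubbs II (cat.), CH2Cl2, reflux
Reagents that add atoms: none
Why: Ring-closing metathesis of the acrylate/terminal alkene pair gives the six-membered unsaturated lactone.

Step 13
Reactants: 17 unsaturated lactone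
Product: 18 (4S,6S)-6-ethyl-4-(prop-1-en-2-yl)oxan-2-one
Conditions: isopropenylmagnesium bromide, CuBr·SMe2 (cat.), THF, −78 → −40 °C
Reagents that add atoms: isopropenylmagnesium bromide, CC(=C)[Mg]Br
Why: Copper-catalysed conjugate addition should occur anti to the C1 ethyl group of the half-chair lactone and so set C3 (4,6-trans).

Step 14
Reactants: 18 lactone
Product: 19 (3S,4S,6S)-6-ethyl-3-(hydroxymethyl)-4-(prop-1-en-2-yl)oxan-2-one
Conditions: LDA, THF, −78 °C; CH2O (gas, from cracked paraformaldehyde)
Reagents that add atoms: formaldehyde, C=O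
Why: Aldol reaction of the lithium enolate with formaldehyde anti to the neighbouring isopropenyl group sets C17 (3,4-trans).

Step 15
Reactants: 19 hydroxymethyl lactone
Product: 21 methyl acetal of the lactol derived from 19 (anomer mixture), via lactol 20 (not isolated)
Conditions: DIBAL-H, CH2Cl2, −78 °C; then MeOH, PPTS (cat.), rt
Reagents that add atoms: methanol, CO
Why: DIBAL reduction to the lactol and acid-catalysed acetalisation mask C18, so that C16 can become an aldehyde without forming an enolisable 1,3-dicarbonyl.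

Step 16
Reactants: 21 acetal alcohol
Product: 22 acetal aldehyde (C16 = CHO)
Conditions: Dess–Martin periodinane, CH2Cl2, rt
Reagents that add atoms: none
Why: Dess–Martin oxidation of the primary alcohol under non-basic conditions should not epimerise C17.

Step 17
Reactants: 22 acetal aldehyde
Product: 23 (Z)-iodoalkene (C17–CH=C(CH3)I, iodine cis to C17)
Conditions: Ph3P(CHICH3)I, NaHMDS, THF/DMPU, −78 °C
Reagents that add atoms: (1-iodoethylidene)triphenylphosphorane (from the phosphonium iodide and NaHMDS), CC(I)=P(c1ccccc1)(c1ccccc1)c1ccccc1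
Why: Stork–Zhao-type Wittig olefination with the α-iodo ylide gives the (Z)-2-iodoalkene, placing iodine cis to C17 as the later Z-C15=C16 bond requires.

Step 18
Reactants: 13 alkynyl lactone; 23 (Z)-iodoalkene
Product: 24 enyne (C13≡C14–C15(Me)=C16)
Conditions: PdCl2(PPh3)2 (cat.), CuI (cat.), Et3N, THF, rt
Reagents that add atoms: none
Why: Sonogashira coupling proceeds with retention of the iodoalkene geometry and at room temperature should outpace ionisation of the allylic lactone.

Step 19
Reactants: 24 enyne
Product: 25 (13Z,15Z)-diene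
Conditions: Zn(Cu/Ag), MeOH/H2O, rt
Reagents that add atoms: none
Why: Activated zinc reduces only the alkyne that is conjugated with an alkene and delivers the cis-alkene, giving the Z,Z-diene.

Step 20
Reactants: 25 diene bearing vinyl (C5) and isopropenyl (C4) groups
Product: 26 ten-membered carbocycle (C18 methyl acetal, C10 TBS ether)
Conditions: Grubbs II (cat.), 1,4-benzoquinone (cat.), toluene, 80 °C, high dilution
Reagents that add atoms: none
Why: Ring-closing metathesis joins the vinyl and isopropenyl groups with loss of ethene; beside the cis,cis-diene the ten-membered ring should accept only the Z-configured C4=C5 bond, and benzoquinone suppresses Ru–H alkene isomerisation.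

Step 21
Reactants: 26 macrocyclic acetal
Product: 28 rhizolutin, via lactol 27 (not isolated)
Conditions: aq. HF, MeCN, rt; then TEMPO (cat.), PhI(OAc)2, CH2Cl2, rt
Reagents that add atoms: water, O
Why: Aqueous HF cleaves the silyl ether and hydrolyses the methyl acetal, and TEMPO/PhI(OAc)2 should oxidise the lactol much faster than the secondary C10 alcohol (lactol-to-lactone oxidation).

Compound list
1 | 3-(trimethylsilyl)prop-2-ynal | C[Si](C)(C)C#CC=O | starting material
2 | (triphenylphosphoranylidene)acetaldehyde | O=CC=P(c1ccccc1)(c1ccccc1)c1ccccc1 | starting material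
3 | (E)-5-(trimethylsilyl)pent-2-en-4-ynal | C[Si](C)(C)C#C/C=C/C=O | intermediate
4 | methyl acetoacetate | CC(=O)CC(=O)OC | starting material
5 | methyl (3R)-2-acetyl-5-oxo-3-[(trimethylsilyl)ethynyl]pentanoate (C6 epimers) | CC(=O)C(C(=O)OC)[C@@H](CC=O)C#C[Si](C)(C)C | intermediate
6 | methyl (1S,4S,6R)-4-hydroxy-2-oxo-6-[(trimethylsilyl)ethynyl]cyclohexane-1-carboxylate | COC(=O)[C@@H]1C(=O)C[C@@H](O)C[C@H]1C#C[Si](C)(C)C | intermediate
7 | methyl (1S,4S,6R)-4-[(tert-butyldimethylsilyl)oxy]-2-oxo-6-[(trimethylsilyl)ethynyl]cyclohexane-1-carboxylate | COC(=O)[C@@H]1C(=O)C[C@@H](O[Si](C)(C)C(C)(C)C)C[C@H]1C#C[Si](C)(C)C | intermediate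
8 | 2-(hydroxymethyl)-5-[(tert-butyldimethylsilyl)oxy]-3-[(trimethylsilyl)ethynyl]cyclohexan-1-ol (C8 epimers) | OC[C@@H]1C(O)C[C@@H](O[Si](C)(C)C(C)(C)C)C[C@H]1C#C[Si](C)(C)C | intermediate
9 | 3-ethynyl-2-(hydroxymethyl)-5-[(tert-butyldimethylsilyl)oxy]cyclohexan-1-ol (C8 epimers) | OC[C@@H]1C(O)C[C@@H](O[Si](C)(C)C(C)(C)C)C[C@H]1C#C | intermediate
10 | 6-ethynyl-2-hydroxy-4-[(tert-butyldimethylsilyl)oxy]cyclohexane-1-carbaldehyde (C8 epimers) | O=C[C@@H]1C(O)C[C@@H](O[Si](C)(C)C(C)(C)C)C[C@H]1C#C | intermediate
11 | 2-ethenyl-3-ethynyl-5-[(tert-butyldimethylsilyl)oxy]cyclohexan-1-ol (C8 epimers) | C=C[C@@H]1C(O)C[C@@H](O[Si](C)(C)C(C)(C)C)C[C@H]1C#C | intermediate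
12 | (2S,3R,5S)-5-[(tert-butyldimethylsilyl)oxy]-2-ethenyl-3-ethynylcyclohexan-1-one | C=C[C@@H]1C(=O)C[C@@H](O[Si](C)(C)C(C)(C)C)C[C@H]1C#C | intermediate
13 | (4S,6S,7S)-4-[(tert-butyldimethylsilyl)oxy]-7-ethenyl-6-ethynyloxepan-2-one | C=C[C@@H]1OC(=O)C[C@@H](O[Si](C)(C)C(C)(C)C)C[C@H]1C#C | intermediate
14 | (S)-2-ethyloxirane | CC[C@H]1CO1 | starting material
15 | (S)-hex-5-en-3-ol | CC[C@H](O)CC=C | intermediate
16 | (S)-hex-5-en-3-yl acrylate | CC[C@H](OC(=O)C=C)CC=C | intermediate
17 | (S)-6-ethyl-5,6-dihydro-2H-pyran-2-one | CC[C@H]1CC=CC(=O)O1 | intermediate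
18 | (4S,6S)-6-ethyl-4-(prop-1-en-2-yl)oxan-2-one | CC[C@H]1C[C@H](C(C)=C)CC(=O)O1 | intermediate
19 | (3S,4S,6S)-6-ethyl-3-(hydroxymethyl)-4-(prop-1-en-2-yl)oxan-2-one | CC[C@H]1C[C@H](C(C)=C)[C@@H](CO)C(=O)O1 | intermediate
20 | lactol of 19 (anomer mixture) | CC[C@H]1C[C@H](C(C)=C)[C@@H](CO)C(O)O1 | intermediate
21 | methyl acetal of lactol 20 (anomer mixture) | CC[C@H]1C[C@H](C(C)=C)[C@@H](CO)C(OC)O1 | intermediate
22 | acetal aldehyde (C16 = CHO) | CC[C@H]1C[C@H](C(C)=C)[C@@H](C=O)C(OC)O1 | intermediate
23 | (Z)-iodoalkene acetal (C17–CH=C(CH3)I) | CC[C@H]1C[C@H](C(C)=C)[C@@H](/C=C(/C)I)C(OC)O1 | intermediate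
24 | enyne from 13 and 23 | C=C[C@@H]1OC(=O)C[C@@H](O[Si](C)(C)C(C)(C)C)C[C@H]1C#C/C(C)=C\[C@H]2C(OC)O[C@@H](CC)C[C@@H]2C(C)=C | intermediate
25 | (13Z,15Z)-diene, metathesis precursor | C=C[C@@H]1OC(=O)C[C@@H](O[Si](C)(C)C(C)(C)C)C[C@H]1/C=C\C(C)=C/[C@H]2C(OC)O[C@@H](CC)C[C@@H]2C(C)=C | intermediate
26 | macrocycle: 10-O-TBS rhizolutin C18 methyl acetal (anomer mixture) | CC[C@H]1C[C@@H]2/C(C)=C\[C@@H]3OC(=O)C[C@@H](O[Si](C)(C)C(C)(C)C)C[C@H]3/C=C\C(C)=C/[C@H]2C(OC)O1 | intermediate
27 | rhizolutin C18 lactol (anomer mixture) | CC[C@H]1C[C@@H]2/C(C)=C\[C@@H]3OC(=O)C[C@@H](O)C[C@H]3/C=C\C(C)=C/[C@H]2C(O)O1 | intermediate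
28 | rhizolutin | CC[C@H]1C[C@@H]2/C(C)=C\[C@@H]3OC(=O)C[C@@H](O)C[C@H]3/C=C\C(C)=C/[C@H]2C(=O)O1 | target

Total step count: 21. Longest linear sequence: 13 steps (steps 1–9, then 18–21).

Steps most likely to fail

Step 20 (ring-closing metathesis). The catalyst may load only slowly on the allylic-ester vinyl group and the hindered isopropenyl group, so cross-metathesis oligomers or attack on the C13=C14 alkene could outrun closure of the strained ten-membered ring. The fallback is relay metathesis, setting out from aldehyde 10. Wittig reaction with hex-5-enylidenetriphenylphosphorane would give the relay dienol F1, and Dess–Martin oxidation the ketone F2. Baeyer–Villiger oxidation with bis(trimethylsilyl) peroxide/TMSOTf, which spares the alkenes, would give the lactone F3. Sonogashira coupling with 23 would give the enyne F4, and Zn(Cu/Ag) reduction the triene F5. With Grubbs II the catalyst should load on the unhindered terminal alkene, expel cyclopentene and so place the ruthenium alkylidene on C5 intramolecularly. Closure onto the isopropenyl group comes back to the route at 26.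

Step 2 (domino Michael/aldol). The aldol half may stall at keto aldehyde 5, settle on the C10 epimer or go on to dehydration. The fallback separates the two bond formations, setting out from 5: the Michael adduct is isolated from the amine-catalysed step run at 0 °C without base. It is then closed by a proline-catalysed intramolecular enamine aldol reaction (6-enolexo; proline enantiomer as required for the S configuration at C10) under kinetic control, which comes back to the route at 6. No new compound arises (F0).

Step 18 (Sonogashira coupling). Pd(0) may ionise the allylic C6–O7 lactone bond to a π-allyl complex, or the alkyne may homocouple. The fallback is a palladium-free route to the Z,Z-diene, setting out from alkyne 13. Stannylation with Bu3SnOMe would give the alkynylstannane F6. Hydrozirconation with Cp2Zr(H)Cl and protonolysis would give the (Z)-alkenylstannane F7. Coupling of F7 with iodide 23 mediated by copper(I) thiophene-2-carboxylate, with retention at both alkenes, comes back to the route at 25 and bypasses 24 and step 19.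

Further compounds
F1 | step 20 | relay dienol (C5=CH(CH2)3CH=CH2 in place of the vinyl group of 11) | C=CCCC/C=C\[C@@H]1C(O)C[C@@H](O[Si](C)(C)C(C)(C)C)C[C@H]1C#C
F2 | step 20 | relay ketone | C=CCCC/C=C\[C@@H]1C(=O)C[C@@H](O[Si](C)(C)C(C)(C)C)C[C@H]1C#C
F3 | step 20 | relay lactone | C=CCCC/C=C\[C@@H]1OC(=O)C[C@@H](O[Si](C)(C)C(C)(C)C)C[C@H]1C#C
F4 | step 20 | relay enyne | C=CCCC/C=C\[C@@H]1OC(=O)C[C@@H](O[Si](C)(C)C(C)(C)C)C[C@H]1C#C/C(C)=C\[C@H]2C(OC)O[C@@H](CC)C[C@@H]2C(C)=C
F5 | step 20 | relay triene, metathesis precursor | C=CCCC/C=C\[C@@H]1OC(=O)C[C@@H](O[Si](C)(C)C(C)(C)C)C[C@H]1/C=C\C(C)=C/[C@H]2C(OC)O[C@@H](CC)C[C@@H]2C(C)=C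
F0 | step 2 | none | none
F6 | step 18 | alkynylstannane of 13 | C=C[C@@H]1OC(=O)C[C@@H](O[Si](C)(C)C(C)(C)C)C[C@H]1C#C[Sn](CCCC)(CCCC)CCCC
F7 | step 18 | (Z)-alkenylstannane | C=C[C@@H]1OC(=O)C[C@@H](O[Si](C)(C)C(C)(C)C)C[C@H]1/C=C\[Sn](CCCC)(CCCC)CCCC
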